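Readings and results were generated by integration for substances that don't exist; noise was put on by code.

Starting material turns into product over free catalyst in closed flasks, and the summer run asks what one flask with more catalyst holds at its last time.

| flask | starting material | free catalyst | product | time |
|---|---|---|---|---|
| noon | 200 mM | 2.00 mM |  |  |
| midnight | 120 mM | 2.00 mM |  |  |
| dawn | 200 mM | 4.00 mM |  |  |
| dusk | 200 mM | 2.00 mM | 100 mM |  |
| summer | 200 mM | 7.00 mM |  | 170 h |

| noon run: time / h | noon run: [product] / mM | midnight run: time / h | midnight run: [product] / mM | dawn run: time / h | dawn run: [product] / mM | dusk run: time / h | dusk run: [product] / mM |
|---|---|---|---|---|---|---|---|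
| 24 | 27.3 | 24 | 11.8 | 24 | 49.8 | 24 | 126.8 |
| 49 | 50.1 | 49 | 23.4 | 49 | 83.3 | 49 | 150.0 |
| 73 | 66.7 | 73 | 31.5 | 73 | 104.4 | 73 | 166.9 |
| 97 | 81.6 | 97 | 38.3 | 97 | 120.0 | 97 | 181.3 |
| 120 | 92.7 | 120 | 45.6 | 120 | 130.5 | 120 | 192.9 |
| 150 | 104.9 | 150 | 51.4 | 150 | 142.9 | 150 | 206.5 |
| 170 | 111.9 | 170 | 55.5 | 170 | 147.5 | 170 | 213.1 |

(readings scatter by 0.6 mM)

- reaction order in [starting material] at the outset, round the charge of the noon run, defined at two percent of the starting material turned into product (one fixed amount of product, the same in the runs compared)
- reaction order in [free catalyst] at the outset, round the charge of the noon run, defined at two percent of the starting material turned into product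
- the midnight run starts with 80.0 mM less of starting material than the noon run, and with no product. Compared where both hold the same amount of starting material, once fifteen percent of what the midnight run was charged with has turned into product, is the midnight run faster, slower or alike (within a tenth)?
- product in the summer run at 170 h, as a share of the starting material charged

- Overall: starting material -> product, with free catalyst as catalyst.
- Constant volume, constant temperature.
- Readings of a species count what is bound in complexes too.
- An order is taken over about fifteen percent of the charge, up and down.

We begin with the end state. The noon run still gains 7.00 mM between its last two readings, so the noon run shows no plateau. The dusk run, counted from its added product, makes 113 mM by its last reading against 111.9 mM in the noon run, so added product barely matters. We therefore take the end to be product equal to the charge. Near equal c(starting material), the midnight run makes 0.492 mM h⁻¹ up to its first reading and the noon run makes 0.483 mM h⁻¹ between 97 h and 120 h, so we expect the two to be alike.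

How fast is that end approached? A fixed time constant would turn the same share of any charge at equal catalyst, but at the first reading the noon run has turned 13.7% and the midnight run 9.83%. Those first readings give an order in starting material of 1.64, closer to two than to one.

So we try a second-order approach, in which the fraction left is one over one plus t/τ. Here τ is the time to fall to half of the charge, and it should shrink in proportion to catalyst and to charge. The noon run's last reading gives 134 h, and scaling that to the summer catalyst gives a share of 81.6%.

The objection is that τ drifts. The noon run's first reading gives 152 h, so in the noon run τ reads shorter the deeper it has gone, and we expect the summer run to go deeper than the noon run. The dawn run is the nearer guide: its hyperbolic time constant, the time divided by charge-over-remainder less one, is 60.5 h. Scaled by catalyst, this gives 34.6 h for the summer run and a share of 83.1%, which is our figure. It may lean low, since our summer share stands above the 73.7% that the dawn run reached at its last reading, and τ read shorter with depth in the noon run.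

The forecast says 1.65 and 1.02 for the orders, alike for the comparison and 84% for the summer run, a share above ours. On the dusk run it reads “so product neither inhibits nor accelerates”.

The flask gives 1.6 and 1.1, alike at a ratio of 1.0, and 83.8%.

    free catalyst + starting material ⇌ catalyst-substrate complex, settled at all times (1.500 L mol⁻¹)
    catalyst-substrate complex + starting material ⇌ doubly bound catalyst, settled at all times (0.8210 L mol⁻¹)
    doubly bound catalyst → product + catalyst-substrate complex (19.01 h⁻¹)
    starting material → product (0.001001 h⁻¹)
    free catalyst + impurity → spent catalyst

Read back from that share, the summer run has τ of 32.9 h, shorter than the 34.6 h we carried. Carried to the midnight run, the dawn τ, stretched for catalyst and charge, puts a quarter of the charge at 67.2 h, and the midnight run takes 68.4 h. The order in free catalyst stands at 1.1 rather than 0.87 because the impurity turns 0.448 mM of the free catalyst charged into spent catalyst at once. In the summer run, taking the impurity away gives 84.7% against 83.8%.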